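## Retrosynthetic overview

1. **Feature.** The bicyclo[2.2.2]octane has bridgeheads C16 and C24 and bridges C15–C14, C30–C29 and C18–C20, and it shares C14, C20 and C24 with cyclopentane C14–C23–C22–C20–C24. C20 is α to C18=O, C24 is β to C30, and C16 is α to C30 and bonded to C18. The C20–C18 bridge therefore comes off by retro-aldol (C16–C18) and retro-Michael (C20–C24). This leaves a spiro cyclohexenone (ring C14–C15–C16–C30–C29–C24) with a 2-methyl-3-oxopropyl arm on C23.
2. **After the cage.** C27 is tied to O26 and used to acylate C29, which gives the γ-lactone. O31 is then brought in from the open groove beside C18=O by conjugate borylation and oxidation. Ring A goes from ketone to enone to ε-lactone (Baeyer–Villiger).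
3. **Before the cage.** The arm comes from radical methallylation at C23. The spiro ring comes from a Diels–Alder reaction of the C14 methylene ketone with a 2-silyloxydiene that already holds C25. The trans-decalin comes from (S)-Wieland–Miescher ketone.
4. **Ring order.** A/B (bought), then the spiro cyclohexene, then cyclopentane plus bicyclooctane in one step, then the γ-lactone, then the ε-lactone.

Key step: step 16

Assumption: atom labels follow the heavy atoms of the target SMILES from left to right (C1 … O31) and are kept for all intermediates; β is the face of ring B (C9, C11, C12, C13, C14, C23) that carries C10; centres that are epimer mixtures or labile (C16, C20, C24, C29, C30 where noted) are drawn without configuration.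

## Route

Step 1
Reactants: 1 (S)-Wieland–Miescher ketone
Product: 2 hydroxy enone (C23 ketone reduced to the equatorial 23β-alcohol, OH cis to C10)
Conditions: NaBH4 (0.3 equiv), EtOH, −10 °C
Reagents that add atoms: none
Why: Chemoselective borohydride reduction: the isolated C23 ketone is more electrophilic than the conjugated C5 carbonyl and takes hydride on the face away from the angular C10 methyl, which should give the equatorial 23β-alcohol (a temporary stereocentre, removed in step 5).

Step 2
Reactants: 2 hydroxy enone
Product: 3 phenylthiomethyl enone (2 with CH2SPh on the enone α-carbon C2)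
Conditions: PhSH, 37% aq CH2O, Et3N, EtOH, reflux
Reagents that add atoms: thiophenol Sc1ccccc1; formaldehyde C=O
Why: Kirk–Petrow thiomethylation: the dienolate of the enone is alkylated at its α-carbon C2 by the sulfanylmethyl electrophile formed from thiophenol and formaldehyde, which installs C1 in a form that lithium later reduces to methyl, and no stereocentre is formed.

Step 3
Reactants: 3 phenylthiomethyl enone
Product: 5 trans-decalone (C5 ketone; gem-dimethyl C2; 9β-methyl; 11α-H; 23β-OH), via dilithium enolate alkoxide 4 (not isolated)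
Conditions: Li, NH3(l)/THF, −78 to −33 °C; then MeI, −78 °C to rt
Reagents that add atoms: lithium [Li] (counter-ion in 4); iodomethane CI
Why: Dissolving-metal reductive alkylation of an enone: lithium cleaves the allylic C–S bond and then reduces the 2-methyl enone to the regiodefined C2=C5 enolate 4, protonation of the β-carbon C11 on the α face sets the trans ring fusion (H11 anti to C10), and methyl iodide alkylates C2 while the lithium alkoxide at C23 stays unmethylated in ammonia.

Step 4
Reactants: 5 trans-decalone
Product: 6 ketal alcohol (C5 as ethylene ketal, 23β-OH)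
Conditions: ethylene glycol, p-TsOH (cat.), benzene, reflux, Dean–Stark
Reagents that add atoms: ethylene glycol OCCO
Why: Acid-catalysed ketalisation with azeotropic removal of water: C5 is the only carbonyl group, the secondary alcohol is inert, and no stereocentre is touched.

Step 5
Reactants: 6 ketal alcohol
Product: 7 ketal ketone (C23 ketone)
Conditions: TPAP (5 mol %), NMO, 4 Å MS, CH2Cl2, rt
Reagents that add atoms: none
Why: Ley–Griffith oxidation of a secondary alcohol under neutral conditions that leave the ketal intact and remove the temporary C23 stereocentre.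

Step 6
Reactants: 7 ketal ketone
Product: 10 α-methylene ketone (C14=C15H2 next to the C23 ketone), via Mannich base 8 (not isolated), via methiodide 9 (not isolated)
Conditions: LDA, THF, −78 °C, then CH2=NMe2+ I−, −78 °C to rt; MeI, CH2Cl2, rt; sat. aq NaHCO3, rt
Reagents that add atoms: Eschenmoser's salt C=[N+](C)C.[I-]; iodomethane CI (in 9 only)
Why: Mannich methylenation: C14 is the only enolisable position because C9 is quaternary, and quaternisation followed by mild-base β-elimination of trimethylamine gives the exocyclic enone, which is used at once to avoid hetero-Diels–Alder dimerisation.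

Step 7
Reactants: 11 ethyl vinyl ketone; 12 allyl tert-butyldimethylsilyl ether
Product: 13 (E)-6-(tert-butyldimethylsilyloxy)hex-4-en-3-one
Conditions: Hoveyda–Grubbs II (3 mol %), CH2Cl2, 40 °C
Reagents that add atoms: none
Why: Olefin cross-metathesis of an electron-rich terminal allyl ether with a vinyl ketone, a selective pairing that should give the E-enone holding C17, C16, C30, C29, C24 and C25.

Step 8
Reactants: 13 (E)-enone
Product: 14 (2Z,4E)-3,6-bis(tert-butyldimethylsilyloxy)hexa-2,4-diene
Conditions: TBSOTf, Et3N, Et2O, 0 °C
Reagents that add atoms: tert-butyldimethylsilyl triflate CC(C)(C)[Si](C)(C)OS(=O)(=O)C(F)(F)F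
Why: Soft enolisation and silylation at the α′-methylene C16 gives the cross-conjugated 2-silyloxydiene, and the Z enol ether (methyl cis to oxygen) places C17 on the outside of the s-cis diene where it does not hinder cycloaddition.

Step 9
Reactants: 10 α-methylene ketone; 14 silyloxydiene
Product: 15 spiro Diels–Alder adduct (spiro C14 with C24 α-equatorial and C15 β-axial; ring C14–C15–C16(Me)–C30(OTBS)=C29–C24(CH2OTBS); C23 ketone; C16 and C24 epimer mixture)
Conditions: toluene, BHT (cat.), sealed tube, 130 °C
Reagents that add atoms: none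
Why: Diels–Alder reaction of an s-cis-locked α-methylene ketone with a 2-silyloxydiene: the siloxy group directs C16 to the methylene carbon C15 ("para" orientation, C30 1,4 to C14), and the diene adds to the α face of C14=C15 because the β face lies under the syn-axial C10 methyl, which sets C14, while C16 and C24 need no control.

Step 10
Reactants: 15 spiro adduct
Product: 16 23β-alcohol
Conditions: LiAlH4, Et2O, 0 °C to rt
Reagents that add atoms: none
Why: Hydride reduction of a ketone flanked by two quaternary carbons: the small hydride enters axially from the α face, anti to the β-axial C10 and C15, to give the equatorial alcohol (a temporary centre), and the silyl enol ether masks C30.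

Step 11
Reactants: 16 23β-alcohol
Product: 18 S-methyl xanthate of 16, via sodium xanthate 17 (not isolated)
Conditions: NaH, THF, 0 °C to rt; CS2; then MeI
Reagents that add atoms: sodium hydride [Na+].[H-] (counter-ion in 17); carbon disulfide S=C=S; iodomethane CI
Why: Xanthate formation as for a Barton–McCombie precursor: the alkoxide adds to the small linear CS2 despite the crowding, and the xanthate is thermally safe because neither neighbour of C23 carries a hydrogen for Chugaev elimination.

Step 12
Reactants: 18 xanthate; 19 methallyltributylstannane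
Product: 20 23α-methallyl compound (C22 α-axial and cis to C24, H23 β)
Conditions: 19 (8 equiv), AIBN (portions), benzene, 80 °C
Reagents that add atoms: none
Why: Keck radical allylation: the stannyl radical cleaves the xanthate, and the C23 radical is captured by the stannane on the axial α face, anti to the two flanking β-axial carbons C10 and C15, which sets C23.

Step 13
Reactants: 20 methallyl compound
Product: 21 spiro enone (C24(CH2OTBS)=C29–C30=O, C16 epimer mixture)
Conditions: Pd(OAc)2 (1.2 equiv), MeCN, 40 °C
Reagents that add atoms: none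
Why: Saegusa–Ito oxidation: the palladium enolate sits at C29 because the cycloaddition fixed the enol ether regiochemistry, and β-hydride elimination of H24 gives the β-substituted enone and removes the uncontrolled C24 centre.

Step 14
Reactants: 21 spiro enone
Product: 23 hydroxy enone (arm C22H2–C20H(Me)–C18H2OH; C20 epimer mixture), via B-alkyl-9-BBN adduct 22 (not isolated)
Conditions: 9-BBN, THF, 0 °C to rt; then NaBO3·4H2O, THF/H2O, rt
Reagents that add atoms: 9-borabicyclo[3.3.1]nonane B1C2CCCC1CCC2 (in 22 only); sodium perborate [Na+].[O-]OB=O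
Why: Anti-Markovnikov hydroboration–oxidation: 9-BBN reacts fastest with the unhindered 1,1-disubstituted alkene, perborate avoids nucleophilic epoxidation of the enone, C20 may form as a mixture because it is epimerised later, and any allylic alcohol from 1,2-reduction at C30 is returned to the enone in step 15.

Step 15
Reactants: 23 hydroxy enone
Product: 24 spiro enone aldehyde (key-step precursor; mixture at C16 and C20)
Conditions: Dess–Martin periodinane, CH2Cl2, rt
Reagents that add atoms: none
Why: Dess–Martin oxidation of the primary alcohol to the aldehyde under conditions that spare the silyl ether, ketal and enone.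

Step 16
Reactants: 24 spiro enone aldehyde
Product: 26 cage hydroxy ketone (C18 carbinol with OH turned towards C30; C30 ketone; C25 OTBS; C5 ketal), via Michael adduct 25 (not isolated)
Conditions: DBU (0.5 equiv), toluene (0.01 M), 60 °C
Reagents that add atoms: none
Why: The amidine reversibly enolises the C18 aldehyde, the C20 enolate adds to the β-carbon C24 of the spiro enone, the resulting C29 enolate is relayed by proton transfer to the C16 enolate, and this attacks the now non-enolisable C18 aldehyde; the closest known reaction type is the intramolecular Michael–aldol (formal anionic [4+2]) annulation of cyclohexenones to bicyclo[2.2.2]octanes. Ring C14–C23–C22–C20–C24 closes 5-(enolexo)-exo-trig, and the aldol closes the two new six-membered rings of the bicyclooctane, 6-(enolexo)-exo-trig when counted through C15–C14 and 6-(enolendo)-exo-trig when counted through C30–C29. C24 is set by the two-atom link C23–C22, which stands axial on the α face beside the equatorial C14–C24 bond and can reach only the enone face turned towards C23. C20 and C16 are set by the cage: only the C20 epimer whose formyl group lies over C16, and only bond formation on the C16 face turned towards C18, can bridge, and because C16 and C20 epimerise and both C–C bonds are reversible, all diastereomers of 24 should converge on 26. C18 is expected with its hydroxyl hydrogen-bonded towards the C30 carbonyl and is removed in step 17. The step needs C16 rather than C29 to act as aldol donor; this is secured because C29 could only close the cyclobutane C29–C24–C20–C18, dehydration is impossible since C16 and C20 are quaternary, and high dilution in an aprotic medium suppresses intermolecular aldol reaction and solvolysis of any C25 dienol ether.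

Step 17
Reactants: 26 cage hydroxy ketone
Product: 27 cage 18,30-diketone
Conditions: Dess–Martin periodinane, CH2Cl2, rt
Reagents that add atoms: none
Why: Dess–Martin oxidation of the hindered β-hydroxy ketone under non-basic conditions, so that retro-aldol opening is avoided and C18 becomes the flat carbonyl that later opens one face of C30.

Step 18
Reactants: 27 diketone
Product: 28 C25 primary alcohol
Conditions: HF·pyridine, pyridine, THF, 0 °C to rt
Reagents that add atoms: none
Why: Fluoride desilylation in a buffered acidic medium, chosen because basic fluoride or hydroxide could open the non-enolisable 1,3-diketone at bridgehead C16 by retro-Claisen attack, while the ketal tolerates buffered HF.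

Step 19
Reactants: 28 alcohol
Product: 29 C25 imidazole-1-carboxylate
Conditions: 1,1′-carbonyldiimidazole, CH2Cl2, rt
Reagents that add atoms: 1,1′-carbonyldiimidazole O=C(n1ccnc1)n1ccnc1
Why: Acyl transfer from carbonyldiimidazole to the only hydroxyl group gives an isolable alkoxycarbonylimidazole that holds C27 within reach of C29.

Step 20
Reactants: 29 imidazole-1-carboxylate
Product: 30 β-keto γ-lactone (C29–C27 bond formed; C29 labile)
Conditions: LiHMDS (2.2 equiv), THF, −78 to 0 °C; then 1 M HCl
Reagents that add atoms: none
Why: Intramolecular Claisen-type C-acylation, 5-(enolexo)-exo-trig: C29 is the only deprotonatable carbon because C16 and C20 are quaternary, and the product is protected in the flask as its stabilised enolate against attack by imidazolide.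

Step 21
Reactants: 30 β-keto lactone
Product: 31 β-hydroxy lactones (mixture at C29 and C30)
Conditions: NaBH4, CeCl3·7H2O, MeOH, −78 °C
Reagents that add atoms: none
Why: Luche-type reduction selects C30 (one tertiary neighbour) over C18 (two quaternary neighbours); hydride is expected to enter through the open groove beside the flat C18 carbonyl and so to place O31 on the C15 side, opposite to the target, and therefore this configuration is not relied on and is removed in step 22.

Step 22
Reactants: 31 β-hydroxy lactones
Product: 33 alkylidene lactone (C29=C30 conjugated to C27), via mesylate 32 (not isolated)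
Conditions: MsCl, Et3N (excess), CH2Cl2, 0 °C to rt
Reagents that add atoms: methanesulfonyl chloride CS(=O)(=O)Cl (in 32 only)
Why: Mesylation and E1cB elimination: H29 is acidified by the lactone carbonyl so all isomers of 31 converge, and the double bond lies between non-bridgehead atoms of a bicyclo[2.2.2]octene and is not strained.

Step 23
Reactants: 33 alkylidene lactone
Product: 35 hydroxy lactone ketal (O31 and C27 both turned towards the C18–C20 bridge as in the target), via C30 pinacol boronate 34 (not isolated)
Conditions: CuCl (10 mol %), DPEphos (10 mol %), NaOt-Bu (15 mol %), B2pin2, MeOH (2 equiv), THF, rt; then NaBO3·4H2O, THF/H2O, rt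
Reagents that add atoms: bis(pinacolato)diboron CC1(C)OB(OC1(C)C)B1OC(C)(C)C(C)(C)O1 (in 34 only); sodium perborate [Na+].[O-]OB=O
Why: Copper-catalysed conjugate borylation followed by stereoretentive oxidation: the boryl-copper reagent should reach C30 through the groove between bridges C30–C29 and C18–C20, which is open because C18 is a flat carbonyl whereas the other groove holds a C15 hydrogen (sets C30), and the enolate should be protonated at C29 anti to the bulky boronate, which turns C27 to the same side as O31 (sets C29).

Step 24
Reactants: 35 hydroxy lactone ketal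
Product: 36 ring A ketone (C5=O)
Conditions: 1 M HCl, THF, rt
Reagents that add atoms: water O
Why: Acid-catalysed ketal hydrolysis, under which the γ-lactone, the hindered C18 ketone and the β-hydroxy lactone unit are stable.

Step 25
Reactants: 36 ring A ketone
Product: 39 ring A enone (C7=C8 conjugated to C5=O; free O31–H), via bis-TMS derivative 37 (not isolated), via enone TMS ether 38 (not isolated)
Conditions: TMSOTf, Et3N, CH2Cl2, 0 °C; Pd(OAc)2, MeCN, rt; 1 M HCl, THF, 0 °C
Reagents that add atoms: trimethylsilyl triflate C[Si](C)(C)OS(=O)(=O)C(F)(F)F (in 37 and 38 only)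
Why: Saegusa–Ito dehydrogenation: C5 can enolise only towards C7 (C2 is quaternary and C18 has no α-hydrogen), the ketone is silylated much faster than the lactone, the silyl triflate also caps O31 so that no oxidant meets the free alcohol, and dilute acid frees O31 at the end.

Step 26
Reactants: 39 ring A enone
Product: 40 andilesin A
Conditions: mCPBA, CH2Cl2, rt, dark
Reagents that add atoms: 3-chloroperbenzoic acid OOC(=O)c1cccc(Cl)c1
Why: Baeyer–Villiger oxidation: the peracid adds to the only accessible ketone C5 (C18 is shielded by the quaternary C16 and C20), the tertiary C2 migrates in preference to the vinylic C7, and the electron-poor C7=C8 bond resists epoxidation, so O4 is inserted between C5 and C2 without touching a stereocentre.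

## Compound list

1 | (S)-Wieland–Miescher ketone | C[C@]12CCC(=O)C=C1CCCC2=O | starting material
2 | 23β-hydroxy enone | C[C@]12CCC(=O)C=C1CCC[C@@H]2O | intermediate
3 | phenylthiomethyl enone | C[C@]12CCC(=O)C(CSc3ccccc3)=C1CCC[C@@H]2O | intermediate
4 | dilithium enolate alkoxide | [Li+].[Li+].CC1=C([O-])CC[C@@]2(C)[C@H]1CCC[C@@H]2[O-] | intermediate
5 | trans-decalone, C5 ketone, 23β-OH | CC1(C)C(=O)CC[C@@]2(C)[C@H]1CCC[C@@H]2O | intermediate
6 | ketal alcohol | CC1(C)C3(OCCO3)CC[C@@]2(C)[C@H]1CCC[C@@H]2O | intermediate
7 | ketal ketone | CC1(C)C3(OCCO3)CC[C@@]2(C)[C@H]1CCCC2=O | intermediate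
8 | Mannich base | CC1(C)C3(OCCO3)CC[C@@]2(C)[C@H]1CCC(CN(C)C)C2=O | intermediate
9 | methiodide of 8 | CC1(C)C3(OCCO3)CC[C@@]2(C)[C@H]1CCC(C[N+](C)(C)C)C2=O.[I-] | intermediate
10 | α-methylene ketone | CC1(C)C3(OCCO3)CC[C@@]2(C)[C@H]1CCC(=C)C2=O | intermediate
11 | ethyl vinyl ketone | CCC(=O)C=C | starting material
12 | allyl tert-butyldimethylsilyl ether | C=CCO[Si](C)(C)C(C)(C)C | starting material
13 | (E)-6-(tert-butyldimethylsilyloxy)hex-4-en-3-one | CCC(=O)/C=C/CO[Si](C)(C)C(C)(C)C | intermediate
14 | (2Z,4E)-3,6-bis(tert-butyldimethylsilyloxy)hexa-2,4-diene | C/C=C(\O[Si](C)(C)C(C)(C)C)/C=C/CO[Si](C)(C)C(C)(C)C | intermediate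
15 | spiro Diels–Alder adduct | CC1(C)C5(OCCO5)CC[C@@]2(C)[C@H]1CC[C@]3(CC(C)C(O[Si](C)(C)C(C)(C)C)=CC3CO[Si](C)(C)C(C)(C)C)C2=O | intermediate
16 | 23β-alcohol | CC1(C)C5(OCCO5)CC[C@@]2(C)[C@H]1CC[C@]3(CC(C)C(O[Si](C)(C)C(C)(C)C)=CC3CO[Si](C)(C)C(C)(C)C)[C@@H]2O | intermediate
17 | sodium xanthate | CC1(C)C5(OCCO5)CC[C@@]2(C)[C@H]1CC[C@]3(CC(C)C(O[Si](C)(C)C(C)(C)C)=CC3CO[Si](C)(C)C(C)(C)C)[C@@H]2OC(=S)[S-].[Na+] | intermediate
18 | S-methyl xanthate | CC1(C)C5(OCCO5)CC[C@@]2(C)[C@H]1CC[C@]3(CC(C)C(O[Si](C)(C)C(C)(C)C)=CC3CO[Si](C)(C)C(C)(C)C)[C@@H]2OC(=S)SC | intermediate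
19 | methallyltributylstannane | C=C(C)C[Sn](CCCC)(CCCC)CCCC | starting material
20 | 23α-methallyl compound | CC1(C)C5(OCCO5)CC[C@@]2(C)[C@H]1CC[C@]3(CC(C)C(O[Si](C)(C)C(C)(C)C)=CC3CO[Si](C)(C)C(C)(C)C)[C@H]2CC(C)=C | intermediate
21 | spiro enone | CC1(C)C5(OCCO5)CC[C@@]2(C)[C@H]1CC[C@]3(CC(C)C(=O)C=C3CO[Si](C)(C)C(C)(C)C)[C@H]2CC(C)=C | intermediate
22 | B-alkyl-9-BBN adduct | CC1(C)C5(OCCO5)CC[C@@]2(C)[C@H]1CC[C@]3(CC(C)C(=O)C=C3CO[Si](C)(C)C(C)(C)C)[C@H]2CC(C)CB6C7CCCC6CCC7 | intermediate
23 | hydroxy enone | CC1(C)C5(OCCO5)CC[C@@]2(C)[C@H]1CC[C@]3(CC(C)C(=O)C=C3CO[Si](C)(C)C(C)(C)C)[C@H]2CC(C)CO | intermediate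
24 | spiro enone aldehyde (key-step precursor) | CC1(C)C5(OCCO5)CC[C@@]2(C)[C@H]1CC[C@]3(CC(C)C(=O)C=C3CO[Si](C)(C)C(C)(C)C)[C@H]2CC(C)C=O | intermediate
25 | Michael adduct (keto aldehyde) | CC1(C)C5(OCCO5)CC[C@@]2(C)[C@H]1CC[C@]13CC(C)C(=O)C[C@]3(CO[Si](C)(C)C(C)(C)C)[C@](C)(C=O)C[C@@H]21 | intermediate
26 | cage hydroxy ketone (key-step product) | CC1(C)C5(OCCO5)CC[C@@]2(C)[C@H]1CC[C@]13C[C@]4(C)[C@@H](O)[C@](C)(C[C@@H]21)[C@@]3(CO[Si](C)(C)C(C)(C)C)CC4=O | intermediate
27 | cage 18,30-diketone | CC1(C)C5(OCCO5)CC[C@@]2(C)[C@H]1CC[C@]13C[C@]4(C)C(=O)[C@](C)(C[C@@H]21)[C@@]3(CO[Si](C)(C)C(C)(C)C)CC4=O | intermediate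
28 | C25 alcohol | CC1(C)C5(OCCO5)CC[C@@]2(C)[C@H]1CC[C@]13C[C@]4(C)C(=O)[C@](C)(C[C@@H]21)[C@@]3(CO)CC4=O | intermediate
29 | C25 imidazole-1-carboxylate | CC1(C)C5(OCCO5)CC[C@@]2(C)[C@H]1CC[C@]13C[C@]4(C)C(=O)[C@](C)(C[C@@H]21)[C@@]3(COC(=O)n6ccnc6)CC4=O | intermediate
30 | β-keto γ-lactone | CC1(C)C5(OCCO5)CC[C@@]2(C)[C@H]1CC[C@]13C[C@]4(C)C(=O)[C@](C)(C[C@@H]21)[C@]31COC(=O)C1C4=O | intermediate
31 | β-hydroxy lactones (C29/C30 mixture) | CC1(C)C5(OCCO5)CC[C@@]2(C)[C@H]1CC[C@]13C[C@]4(C)C(=O)[C@](C)(C[C@@H]21)[C@]31COC(=O)C1C4O | intermediate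
32 | mesylate of 31 | CC1(C)C5(OCCO5)CC[C@@]2(C)[C@H]1CC[C@]13C[C@]4(C)C(=O)[C@](C)(C[C@@H]21)[C@]31COC(=O)C1C4OS(C)(=O)=O | intermediate
33 | alkylidene lactone | CC1(C)C5(OCCO5)CC[C@@]2(C)[C@H]1CC[C@]13C[C@]4(C)C(=O)[C@](C)(C[C@@H]21)[C@]31COC(=O)C1=C4 | intermediate
34 | C30 pinacol boronate | CC1(C)C5(OCCO5)CC[C@@]2(C)[C@H]1CC[C@]13C[C@]4(C)C(=O)[C@](C)(C[C@@H]21)[C@]31COC(=O)[C@H]1[C@H]4B6OC(C)(C)C(C)(C)O6 | intermediate
35 | hydroxy lactone ketal | CC1(C)C5(OCCO5)CC[C@@]2(C)[C@H]1CC[C@]13C[C@]4(C)C(=O)[C@](C)(C[C@@H]21)[C@]31COC(=O)[C@H]1[C@H]4O | intermediate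
36 | ring A ketone | CC1(C)C(=O)CC[C@@]2(C)[C@H]1CC[C@]13C[C@]4(C)C(=O)[C@](C)(C[C@@H]21)[C@]31COC(=O)[C@H]1[C@H]4O | intermediate
37 | bis-TMS derivative (C5 enol ether, O31 ether) | CC1(C)C(O[Si](C)(C)C)=CC[C@@]2(C)[C@H]1CC[C@]13C[C@]4(C)C(=O)[C@](C)(C[C@@H]21)[C@]31COC(=O)[C@H]1[C@H]4O[Si](C)(C)C | intermediate
38 | enone TMS ether | CC1(C)C(=O)C=C[C@@]2(C)[C@H]1CC[C@]13C[C@]4(C)C(=O)[C@](C)(C[C@@H]21)[C@]31COC(=O)[C@H]1[C@H]4O[Si](C)(C)C | intermediate
39 | ring A enone | CC1(C)C(=O)C=C[C@@]2(C)[C@H]1CC[C@]13C[C@]4(C)C(=O)[C@](C)(C[C@@H]21)[C@]31COC(=O)[C@H]1[C@H]4O | intermediate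
40 | andilesin A | CC1(C)OC(=O)C=C[C@@]2(C)[C@H]1CC[C@]13C[C@]4(C)C(=O)[C@](C)(C[C@@H]21)[C@]31COC(=O)[C@H]1[C@H]4O | target

## Step count and risks

Total step count: 26. Longest linear sequence: 24 (steps 1–6 and 9–26; steps 7–8 form the diene branch).

**Step 16 (key cascade).**
- What may go wrong: the Michael addition must join two fully substituted carbons next to the spiro centre. The equilibrium may therefore stay on the open-chain side, γ-deprotonation at C25 may deconjugate the enone, or intermolecular aldol condensation may take over.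
- Fallback: it sets out from 24 and replaces the reversible anionic cascade by an irreversible silyl-transfer sequence. The aldehyde is silylated selectively (TBSOTf 1.05 equiv, Et3N, CH2Cl2, −78 °C) to the aldehyde silyl enol ether F1. Catalytic Tf2NH (CH2Cl2, −78 °C) then triggers an intramolecular Mukaiyama–Michael addition with silyl transfer, which gives the C30 silyl enol ether aldehyde F2. One equivalent of TBAF (THF, −78 to 0 °C) releases the C29 enolate, which equilibrates to the C16 enolate and closes the aldol. The route is rejoined at 26.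

**Step 12 (radical methallylation).**
- What may go wrong: capture of the doubly neopentyl C23 radical by the stannane may be slow. That would allow premature hydrogen abstraction, or β-scission of the C14–C24 bond towards a siloxyallyl radical.
- Fallback: it sets out from 18 and uses a polarity-matched, much faster Giese addition. Methyl methacrylate, (TMS)3SiH and AIBN (toluene, 85 °C, slow addition) should give the methyl ester F3 with the same α-axial attack. LiAlH4 (Et2O, 0 °C) reduces it to the primary alcohol F4, with the silyl enol ether intact. Pd(OAc)2 (MeCN, 40 °C) then unveils the enone. The route is rejoined at 23, so steps 13 and 14 are bypassed.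

**Step 23 (conjugate borylation).**
- What may go wrong: the ligated boryl-copper may not reach the neopentyl C30, it may show poor facial selectivity, or protonation at C29 may occur from the wrong side.
- Fallback: it sets out from 33 and delivers oxygen directly with a small nucleophile. Nucleophilic epoxidation (t-BuOOH, DBU, CH2Cl2, rt) through the same open groove should give the α,β-epoxy lactone F5. SmI2 (THF/MeOH, −78 °C) then cleaves the C29–O bond reductively, with protonation anti to the C30 alkoxide. The route is rejoined at 35.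

## Further compounds

F1 | step 16 | aldehyde silyl enol ether of 24 | CC1(C)C5(OCCO5)CC[C@@]2(C)[C@H]1CC[C@]3(CC(C)C(=O)C=C3CO[Si](C)(C)C(C)(C)C)[C@H]2CC(C)=CO[Si](C)(C)C(C)(C)C
F2 | step 16 | C30 silyl enol ether aldehyde (Mukaiyama–Michael product) | CC1(C)C5(OCCO5)CC[C@@]2(C)[C@H]1CC[C@]13CC(C)C(O[Si](C)(C)C(C)(C)C)=C[C@]3(CO[Si](C)(C)C(C)(C)C)[C@](C)(C=O)C[C@@H]21
F3 | step 12 | methyl ester from Giese addition | CC1(C)C5(OCCO5)CC[C@@]2(C)[C@H]1CC[C@]3(CC(C)C(O[Si](C)(C)C(C)(C)C)=CC3CO[Si](C)(C)C(C)(C)C)[C@H]2CC(C)C(=O)OC
F4 | step 12 | primary alcohol with silyl enol ether | CC1(C)C5(OCCO5)CC[C@@]2(C)[C@H]1CC[C@]3(CC(C)C(O[Si](C)(C)C(C)(C)C)=CC3CO[Si](C)(C)C(C)(C)C)[C@H]2CC(C)CO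
F5 | step 23 | α,β-epoxy lactone | CC1(C)C5(OCCO5)CC[C@@]2(C)[C@H]1CC[C@]13C[C@]4(C)C(=O)[C@](C)(C[C@@H]21)[C@]31COC(=O)[C@@]16O[C@H]64
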